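In a one-step world the product is there as soon as the charge has reacted; here links stand between the two as an intermediate, so a clock keeps running after the last drop.

| setting | eta | beta | theta | ash | maple | alder | elm |
|---|---|---|---|---|---|---|---|
| first end groups | 0.33 M | 0.33 M | 0.33 M | 0.33 M (fed, over 50 min) | 0.33 M | 0.33 M | 0.33 M |
| second end groups | 0.347 M | 0.347 M | 0.347 M | 0.347 M | 0.347 M | 0.347 M (fed, over 50 min) | 0.347 M (in portions, 3, over 50 min) |
| one-sided end groups | 0.033 M | 0.046 M | 0.073 M | 0.0330 M | 0.0330 M | 0.0330 M | 0.0330 M |
| protic impurity | 0.165 M | 0.165 M | 0.165 M | 0.165 M | 0.165 M | 0.165 M | 0.165 M |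
| remark | run made earlier | run made earlier | run made earlier | all else is in the flask from the start; the feed brings no volume worth counting | everything together at the start | all else is in the flask from the start; the feed brings no volume worth counting | first portion at the start, last at 50 min |
| time |  |  |  | 80 min | 80 min | 80 min | 80 min |

| run | time / min | over-reaction product / % | links / % |
|---|---|---|---|
| eta | 6.00 | 9 | 45 |
| eta | 10.0 | 19 | 46 |
| eta | 15.0 | 31 | 40 |
| eta | 25.0 | 53 | 27 |
| eta | 30.0 | 59 | 22 |
| eta | 50.0 | 72 | 9 |
| eta | 80.0 | 80 | 1 |
| beta | 15.0 | 32 | 37 |
| beta | 30.0 | 55 | 22 |
| beta | 40.0 | 64 | 13 |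
| beta | 60.0 | 73 | 4 |
| beta | 80.0 | 76 | 2 |
| beta | 90.0 | 77 | 1 |
| theta | 8.00 | 20 | 42 |
| theta | 12.0 | 23 | 38 |
| theta | 20.0 | 39 | 28 |
| theta | 25.0 | 48 | 23 |
| theta | 40.0 | 59 | 8 |
| theta | 60.0 | 69 | 2 |
| theta | 90.0 | 72 | 0 |

(readings scatter by 1.5 percentage points)

- the numbers in the tables scatter by 1.5 percentage points (one standard deviation)
- what may be going on: first end groups + one-sided end groups -> capped ends; first end groups + second end groups -> links; first end groups + protic impurity -> quenched substrate; links -> over-reaction product

1. the flask that comes out highest in amount of over-reaction product, in percent of the first end groups charged, or "all alike" when all lie within 1.5 percentage points (ash / maple / alder / elm / all alike)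
2. over-reaction product at the end, in percent of the first end groups charged, ash
3. over-reaction product at the end, in percent of the first end groups charged, maple
4. over-reaction product at the end, in percent of the first end groups charged, alder
5. over-reaction product at the end, in percent of the first end groups charged, elm

**Which clock, and where do you read it?** In the beta run, links plus product are 77.0% at 30.0 min and 78.0% at 90.0 min, so from 30.0 min beta's links are mostly just decaying. They fall from 22% to 4% by 60.0 min, a first-order reading of 0.0568 /min. The link half-life, the time a standing stock of links takes to fall to half with none arriving, is therefore 12.2 min, with the scatter of those readings.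

**Maple?** It repeats the eta recipe, and eta read 80% product and 1% links at 80.0 min. Those two readings add up to 81.0% for links plus product, and I take that as my ceiling, with its scatter.

**Ash?** I keep that ceiling and ask what is still link. First round: links are born evenly over 50 min, decay at the rate above, and then have 30.0 min more, which leaves 4.88%. Second round: I put that answer back, because a drop does not link at once. Eta took 6.00 min to reach 66.7% of its ceiling, so I shift the births by that lag. My estimate for ash is then 6.86% links and 74.1% product.

**Weak spot?** Eta's lag was read in a flask that started at [second end groups] = 0.347 M. The ceiling leaves about 0.0797 M late in ash, so the lag may run longer and my link figure low.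

**Alder and elm?** The half-life gives the tail, not the selectivity, so I leave their yields to the forecast.

The forecast names maple: 80% (78% to 82%) for maple and 75% (71% to 78%) for ash, where “links form late”. It gives 59% (52% to 65%) for alder and 58% (51% to 64%) for elm.

    first end groups + one-sided end groups → capped ends (k = 0.710 /M/s)
    first end groups + second end groups → links (k = 0.0140 /M/s)
    first end groups + protic impurity → quenched substrate (k = 0.00170 /M/s)
    links → over-reaction product (k = 9.20 × 10⁻⁴ /s)

Maple is highest at 80.0%, with ash at 72.3%, alder at 61.3% and elm at 62.2%. Ash has not come to rest: from 25.8% links at 50.0 min, 30.0 min at a half-life of 12.2 min with no links arriving would leave 4.69%, yet 8.63% stand, with 14.3% first end groups present when the feed ended. Alder, from 17.6% links, would keep 3.20%; 4.46% stand, after 3.99% first end groups at that time. Ten times the time lifts ash to 81.7%, level with maple's 81.7%, and alder to 65.9%.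

The readings come from a simulation from invented constants, noise included.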